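**Plan**

- Feature: the target's only amine nitrogen, the secondary amine N4, lies between a three-carbon arm ending at amide N1 and a four-carbon arm ending at amide N8. Each amide nitrogen already carries an (E)-4-hydroxycinnamoyl group, and the only rings are the two para-hydroxyphenyl rings, which are bought and not built.
- Retrosynthesis: the N4–CH2 bond of the three-carbon arm is cut first (primary amine plus aldehyde). The two amide C(O)–N bonds are cut next, leading back to one active ester of p-coumaric acid, mono-Boc-putrescine and 3,3-diethoxypropan-1-amine.
- Forward: the N-hydroxysuccinimide ester of p-coumaric acid acylates each amine. Boc cleavage frees the four-carbon amine and acetal hydrolysis frees the three-carbon aldehyde. The two monoamides are joined last by imine formation and borohydride reduction.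
- No ring is closed and the target has no stereocentre. Both E double bonds come from commercial (E)-p-coumaric acid and are not touched; light is excluded throughout to avoid E/Z isomerisation.

Key step: step 6

Remark: the phenols are carried unprotected, on the assumption that an N-hydroxysuccinimide ester acylates an aliphatic amine much faster than a phenol; spermidine numbering is used (N1 on the three-carbon arm, N4 central, N8 on the four-carbon arm).

**Route**

Step 1
Reactants: 1 (E)-p-coumaric acid
Product: 2 p-coumaric acid N-hydroxysuccinimide ester
Conditions: N-hydroxysuccinimide, DCC, THF, 0 °C to rt, dark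
Reagents that add atoms: N-hydroxysuccinimide, ON1C(=O)CCC1=O
Why: Carbodiimide-mediated active-ester formation (Steglich-type activation), in which DCC dehydrates the acid/N-hydroxysuccinimide pair while the un-ionised phenol is too weak a nucleophile to compete under these neutral conditions.

Step 2
Reactants: 2 p-coumaric acid N-hydroxysuccinimide ester; 3 N-Boc-1,4-diaminobutane
Product: 4 N-Boc-N'-(p-coumaroyl)putrescine
Conditions: Et3N, THF, 0 °C to rt
Reagents that add atoms: none
Why: Aminolysis of an active ester (amide bond formation), in which the primary aliphatic amine is by far the best nucleophile present and neither the phenol nor the carbamate N–H is acylated.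

Step 3
Reactants: 4 N-Boc-N'-(p-coumaroyl)putrescine
Product: 6 N-(4-aminobutyl)-p-coumaramide (p-coumaroylputrescine), via hydrochloride salt 5 (not isolated)
Conditions: HCl (4 M in 1,4-dioxane), 0 °C to rt; then 1 M NaOH (pH 10)
Reagents that add atoms: none
Why: Acidolysis of the tert-butyl carbamate (loss of the tert-butyl cation as isobutene, then decarboxylation of the carbamic acid) should leave the secondary amide, the phenol and the alkene untouched, and NaOH then frees the amine from its hydrochloride.

Step 4
Reactants: 2 p-coumaric acid N-hydroxysuccinimide ester; 7 3,3-diethoxypropan-1-amine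
Product: 8 N-(3,3-diethoxypropyl)-p-coumaramide
Conditions: Et3N, THF, 0 °C to rt
Reagents that add atoms: none
Why: Aminolysis of an active ester (amide bond formation) under basic, non-aqueous conditions to which the diethyl acetal is inert.

Step 5
Reactants: 8 N-(3,3-diethoxypropyl)-p-coumaramide
Product: 9 N-(3-oxopropyl)-p-coumaramide
Conditions: 1 M HCl (aq.), THF, 0 °C to rt; used at once
Reagents that add atoms: water, O
Why: Acid-catalysed acetal hydrolysis through the oxocarbenium ion, which the secondary amide and the phenol should tolerate in dilute acid at room temperature, and a 3-amidopropanal cannot close to a five-membered cyclic hemiaminal, so the open aldehyde is expected.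

Step 6
Reactants: 6 N-(4-aminobutyl)-p-coumaramide; 9 N-(3-oxopropyl)-p-coumaramide
Product: 11 N1,N8-bis(p-coumaroyl)spermidine, via imine 10 (not isolated)
Conditions: 6 (1.2 equiv), MeOH, 3 Å MS, rt, dark; then NaBH4, 0 °C
Reagents that add atoms: none
Why: The primary amine of 6 adds to the aldehyde of 9 and loses water to give aldimine 10, whose C=N bond then takes up hydride from NaBH4, so that the N4–CH2 bond of the three-carbon arm is the only skeletal bond made. The closest known reaction type is the stepwise (indirect) reductive amination of 3-(acylamino)propanals with primary amines, the standard chain-extension step of polyamine synthesis. No ring closes and no stereocentre is created, the two E alkenes and the para-hydroxyphenyl rings being spectators. The step needs single alkylation of the amine, reduction of C=N in preference to the two conjugated amides, and survival of the β-amido aldehyde against β-elimination. Single alkylation is secured because 6 holds the only amine nitrogen of either partner (all others are amide nitrogens) and, used in slight excess, consumes the aldehyde as the imine before any hydride or secondary amine is present. NaBH4 in methanol at 0 °C does not reduce cinnamamides, and under these neutral conditions the amide nitrogen is too poor a leaving group for acrolein to be expelled at a useful rate.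

**Compound list**

1 | (E)-p-coumaric acid; (E)-3-(4-hydroxyphenyl)prop-2-enoic acid | OC(=O)/C=C/c1ccc(O)cc1 | starting material
2 | p-coumaric acid N-hydroxysuccinimide ester; 2,5-dioxopyrrolidin-1-yl (E)-3-(4-hydroxyphenyl)prop-2-enoate | O=C(/C=C/c1ccc(O)cc1)ON1C(=O)CCC1=O | intermediate
3 | N-Boc-1,4-diaminobutane; tert-butyl (4-aminobutyl)carbamate | NCCCCNC(=O)OC(C)(C)C | starting material
4 | N-Boc-N'-(p-coumaroyl)putrescine; tert-butyl (4-{[(E)-3-(4-hydroxyphenyl)prop-2-enoyl]amino}butyl)carbamate | CC(C)(C)OC(=O)NCCCCNC(=O)/C=C/c1ccc(O)cc1 | intermediate
5 | N-(4-aminobutyl)-p-coumaramide hydrochloride (not isolated) | [NH3+]CCCCNC(=O)/C=C/c1ccc(O)cc1.[Cl-] | intermediate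
6 | N-(4-aminobutyl)-p-coumaramide (p-coumaroylputrescine); (E)-N-(4-aminobutyl)-3-(4-hydroxyphenyl)prop-2-enamide | NCCCCNC(=O)/C=C/c1ccc(O)cc1 | intermediate
7 | 3,3-diethoxypropan-1-amine | CCOC(CCN)OCC | starting material
8 | N-(3,3-diethoxypropyl)-p-coumaramide; (E)-N-(3,3-diethoxypropyl)-3-(4-hydroxyphenyl)prop-2-enamide | CCOC(CCNC(=O)/C=C/c1ccc(O)cc1)OCC | intermediate
9 | N-(3-oxopropyl)-p-coumaramide; (E)-3-(4-hydroxyphenyl)-N-(3-oxopropyl)prop-2-enamide | O=CCCNC(=O)/C=C/c1ccc(O)cc1 | intermediate
10 | aldimine from 6 and 9 (not isolated; C=N geometry not defined) | O=C(/C=C/c1ccc(O)cc1)NCCCCN=CCCNC(=O)/C=C/c1ccc(O)cc1 | intermediate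
11 | N1,N8-bis(p-coumaroyl)spermidine | O=C(/C=C/c1ccc(O)cc1)NCCCCNCCCNC(=O)/C=C/c1ccc(O)cc1 | target

**Step count**

Total: 6 steps. Longest linear sequence: 4 steps (steps 1, 2, 3 and 6; the branch through steps 1, 4, 5 and 6 is equally long).

**Steps most likely to fail, with fallbacks**

Step 6. Two processes threaten it. The new secondary amine may be alkylated a second time by aldehyde not yet bound as the imine. The β-amido aldehyde or its imine may also lose the amide by β-elimination before hydride arrives. The fallback sets out from 6 and returns at 11. It makes the same N4–CH2 bond by reductive amination, but with a robust carbamate aldehyde, and adds the second coumaroyl group last.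
- Amine 6 would be condensed in MeOH with commercial tert-butyl (3-oxopropyl)carbamate to give the N-Boc aldimine F1.
- NaBH4 at 0 °C would reduce F1 in the same flask to N1-Boc-N8-(p-coumaroyl)spermidine F2.
- HCl in dioxane would cleave the carbamate to N8-(p-coumaroyl)spermidine dihydrochloride F3.
- NaOH would free the triamine N8-(p-coumaroyl)spermidine F4.
- One equivalent of active ester 2, added slowly at −20 °C in DMF, would acylate the primary amine N1 in preference to the more hindered secondary amine N4 and give 11. This selectivity is a standard tactic of polyamine acylation.

Step 5. The aldehyde may be lost during acid hydrolysis and isolation through aldol self-condensation, condensation of the amide N–H with the aldehyde to oligomeric N-acyl hemiaminals, or β-elimination. The fallback sets out from 2 and returns at 9. It reaches the aldehyde by oxidative glycol cleavage under neutral conditions instead of acid hydrolysis.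
- Ester 2 would acylate commercial racemic 4-aminobutane-1,2-diol (Et3N, DMF) to give racemic N-(3,4-dihydroxybutyl)-p-coumaramide F5.
- NaIO4 in THF/water at 0 °C and pH 7 would cleave the 1,2-diol to 9. Glycol cleavage is much faster than any periodate oxidation of a para-substituted phenol, and the stereocentre of F5 disappears in the cleavage.

Step 3. The tert-butyl cation may alkylate the electron-rich phenol ring, and the amphoteric free base may be lost to the aqueous phase during neutralisation. The fallback sets out from 2 and returns at 6. It carries the amine as an azide and unmasks it without acid.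
- Ester 2 would acylate commercial 4-azidobutan-1-amine (Et3N, THF) to give N-(4-azidobutyl)-p-coumaramide F6.
- Staudinger reduction (PPh3, THF/water, rt to 50 °C) would pass through the iminophosphorane F7, which water hydrolyses in the flask to the free base 6.
- The phosphine oxide would be removed by trituration with toluene.

**Further compounds**

F1 | step 6 | N-Boc aldimine from 6 and tert-butyl (3-oxopropyl)carbamate (not isolated) | CC(C)(C)OC(=O)NCCC=NCCCCNC(=O)/C=C/c1ccc(O)cc1
F2 | step 6 | N1-Boc-N8-(p-coumaroyl)spermidine | CC(C)(C)OC(=O)NCCCNCCCCNC(=O)/C=C/c1ccc(O)cc1
F3 | step 6 | N8-(p-coumaroyl)spermidine dihydrochloride | [NH3+]CCC[NH2+]CCCCNC(=O)/C=C/c1ccc(O)cc1.[Cl-].[Cl-]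
F4 | step 6 | N8-(p-coumaroyl)spermidine | NCCCNCCCCNC(=O)/C=C/c1ccc(O)cc1
F5 | step 5 | racemic N-(3,4-dihydroxybutyl)-p-coumaramide | OCC(O)CCNC(=O)/C=C/c1ccc(O)cc1
F6 | step 3 | N-(4-azidobutyl)-p-coumaramide | [N-]=[N+]=NCCCCNC(=O)/C=C/c1ccc(O)cc1
F7 | step 3 | iminophosphorane from F6 and PPh3 (not isolated) | O=C(/C=C/c1ccc(O)cc1)NCCCCN=P(c1ccccc1)(c1ccccc1)c1ccccc1
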